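**Assumptions (one line each)**
- The drimane half of the target is the natural labdane series (5S, 9R, 10S). I checked that it matches (+)-sclareolide (3aR,5aS,9aS,9bR).
- The B-ring quinone is attacked by the alkyl radical at C-6′ (next to the chromone-bearing carbon), and the C-7 oxidation at the end discriminates between the two alkenes.

**Retrosynthesis**
1. Target ← late allylic oxidation of the exocyclic 8(17)-ene to the α-methylene ketone (SeO2/TBHP, then MnO2).
2. Key disconnection (no Diels–Alder): the quaternary C-1′ stereocentre and the cyclohexene ring come from a Lewis-acid 6-endo quinone–alkene (ene/Prins-type) cyclisation of a 6-alkyl-2-chromonyl-5-methoxybenzoquinone carrying an (E)-trisubstituted alkene.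
3. The alkylquinone ← Ag/persulfate decarboxylative radical alkylation of the chromonyl quinone with an acid made from sclareolide (lactol → isopropenyl carbinol → Eschenmoser–Claisen → dehydration → hydrolysis).
4. The chromonyl quinone ← CAN oxidation of a 2′,4′,5′-trimethoxyflavone ← chalcone ← commercial phloroacetophenone and 2,4,5-trimethoxybenzaldehyde.
5. Ring order: trans-decalin (from sclareolide), chromone, quinone unmasked, cyclohexene ring closed in the key step, exocyclic enone last.

## Route

**Step 1**
Reactants: 1 (+)-sclareolide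
Product: 2 sclareolide lactol (12-hydroxy-ambrox, anomeric mixture)
Conditions: DIBAL-H, CH2Cl2, –78 °C
Reagents that add atoms: none
Why: Partial lactone reduction stops at the lactol, and the decalin stereocentres (C5, C9, C10, C8) are untouched.

**Step 2**
Reactants: 2 lactol; 3 isopropenylmagnesium bromide
Product: 4 diol: the 8α-hydroxy decalin whose C-9 side chain is CH2–CH(OH)–C(CH3)=CH2 (C-12 epimers, stereodescriptors as in sclareol)
Conditions: 3 (3 equiv), THF, 0 °C to rt
Reagents that add atoms: isopropenylmagnesium bromide, C=C(C)[Mg]Br (compound 3, adds C3H5)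
Why: The Grignard reagent opens the lactol to the hydroxy-aldehyde and adds 1,2 (Grignard addition); the new C-12 carbinol stereocentre is destroyed in Step 3, so its configuration does not matter.

**Step 3**
Reactants: 4 diol; 5 N,N-dimethylacetamide dimethyl acetal
Product: 6 (E)-N,N-dimethyl-6-[(8α-hydroxydecalinyl)]-4-methylhex-4-enamide (E-C12=C13 alkene, 8α-OH retained)
Conditions: 5 (5 equiv), xylene, 140 °C, sealed tube
Reagents that add atoms: N,N-dimethylacetamide dimethyl acetal, CC(OC)(OC)N(C)C (compound 5, adds CH2C(=O)NMe2)
Why: Eschenmoser–Claisen [3,3] proceeds through a chair TS with C-11 equatorial, so it gives the (E)-trisubstituted alkene with the required two-carbon chain. These conditions are neutral, which avoids Ambrox-type cyclisation of the 8-OH onto C-12.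

**Step 4**
Reactants: 6 hydroxy amide
Product: 7 8(17)-ene amide (exocyclic methylene, E-alkene)
Conditions: Burgess reagent, benzene, 50 °C (Δ8(17) isomer separated on AgNO3–SiO2)
Reagents that add atoms: none
Why: Syn-elimination (Burgess dehydration) of the equatorial tertiary 8α-OH mainly uses the C-17 methyl hydrogens, so the exocyclic methylene is the major product and no stereocentre is touched.

**Step 5**
Reactants: 7 amide
Product: 8 acid, (E)-6-(drimane-type 8(17)-ene)-4-methylhex-4-enoic acid
Conditions: KOH, ethylene glycol/H2O, 185 °C; then H3O+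
Reagents that add atoms: water, O (with KOH, [K+].[OH-])
Why: Forcing base hydrolysis of the tertiary amide leaves the alkenes and the decalin stereocentres intact.

**Step 6**
Reactants: 9 2′,4′,6′-trihydroxyacetophenone; 10 2,4,5-trimethoxybenzaldehyde
Product: 11 2′,4′,6′-trihydroxy-2,4,5-trimethoxychalcone
Conditions: aq. KOH, EtOH, rt, 48 h
Reagents that add atoms: none
Why: Claisen–Schmidt aldol condensation.

**Step 7**
Reactants: 11 chalcone
Product: 12 5,7-dihydroxy-2-(2,4,5-trimethoxyphenyl)chromone
Conditions: I2 (0.2 equiv), DMSO, 130 °C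
Reagents that add atoms: none
Why: Oxidative cyclisation of the 2′-hydroxychalcone (iodine-mediated oxa-Michael, then oxidation) gives the flavone without protecting groups.

**Step 8**
Reactants: 12 flavone
Product: 13 2-(5,7-dihydroxychromon-2-yl)-5-methoxy-1,4-benzoquinone
Conditions: CAN (2.2 equiv), MeCN/H2O 3:1, 0 °C, 10 min
Reagents that add atoms: water, O
Why: CAN oxidative demethylation converts the para-dimethoxy pair (C-2′, C-5′) to the quinone and leaves the 4′-OMe as the vinylogous-ester methoxy.

**Step 9**
Reactants: 13 quinone; 8 acid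
Product: 14 6-alkyl quinone (alkyl = CH2CH2C(CH3)=CH–CH2–drimane, E)
Conditions: AgNO3 (0.3 equiv), (NH4)2S2O8 (2.5 equiv), MeCN/H2O 1:1, NaH2PO4 buffer, 60 °C
Reagents that add atoms: none
Why: Fieser–Jacobsen oxidative decarboxylative radical alkylation; the nucleophilic primary radical adds at C-6′, which gives the chromone-stabilised radical at C-1′, and persulfate re-oxidises to the quinone.

**Step 10** (key step)
Reactants: 14 alkylquinone
Product: 15 7-deoxo cyclised enedione (cis-fused cyclohexene, quaternary C-1′ bearing the chromone, C-6′–H)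
Conditions: Me2AlCl (4 equiv), CH2Cl2, –78 °C to –20 °C, 3 h; Rochelle salt work-up
Reagents that add atoms: none (the methyl is lost as CH4)
Why: Proposed new method: Me2AlCl activates the C-5′ carbonyl, so C-1′ (the carbon β to that carbonyl) is attacked in a 6-endo fashion by C-12 of the (E)-trisubstituted alkene, giving a tertiary C-13 cation and an aluminium enolate; intramolecular proton transfer from C-14–H (a six-membered, ene-like transfer to the enolate O) forms the ring C13=C14 alkene, and tautomerisation protonates C-6′. The closest known chemistry is Snider-type Me2AlCl-promoted ene reactions and 6-endo cation–olefin closures. The six-membered tether forces the cis ring fusion, the (E)-alkene in a chair-like cyclohexane-1,4-diyl-type TS places C-11 pseudo-equatorial and the chromone pseudo-axial (cis), and the C-6′–H settles to the cis-fused isomer on work-up; C-9 gives only weak control over C-12, so I expect a diastereomer mixture from which the desired one is separated by HPLC.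

**Step 11**
Reactants: 15 exocyclic alkene
Product: 16 7-hydroxy-8(17)-ene (C-7 epimers)
Conditions: SeO2 (0.5 equiv), TBHP (4 equiv), CH2Cl2, 0 °C to rt
Reagents that add atoms: tert-butyl hydroperoxide, CC(C)(C)OO (adds O)
Why: Riley/Sharpless allylic oxidation (Se-ene then [2,3]-shift) hydroxylates the ring CH2 next to the exocyclic methylene, as in kaurene C-15 oxidation, and the shielded ring-alkene should be less reactive.

**Step 12**
Reactants: 16 allylic alcohol
Product: 17 dichrostachine L
Conditions: activated MnO2 (30 equiv), CH2Cl2/acetone, rt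
Reagents that add atoms: none
Why: MnO2 selectively oxidises the allylic alcohol to the α-methylene ketone, and both C-7 epimers converge on one product.

## Compound list

| # | Name | SMILES | Role |
|---|---|---|---|
| 1 | (+)-sclareolide | O=C1C[C@@H]2[C@@]3(C)CCCC(C)(C)[C@@H]3CC[C@@]2(C)O1 | starting material |
| 2 | sclareolide lactol | OC1C[C@@H]2[C@@]3(C)CCCC(C)(C)[C@@H]3CC[C@@]2(C)O1 | intermediate |
| 3 | isopropenylmagnesium bromide | C=C(C)[Mg]Br | starting material |
| 4 | 8α-hydroxy, 12-hydroxy-13-ene diol (C-12 epimers) | C=C(C)C(O)C[C@@H]1[C@@]2(C)CCCC(C)(C)[C@@H]2CC[C@@]1(C)O | intermediate |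
| 5 | N,N-dimethylacetamide dimethyl acetal | CC(OC)(OC)N(C)C | starting material |
| 6 | (E)-hydroxy amide | CN(C)C(=O)CC/C(C)=C/C[C@@H]1[C@@]2(C)CCCC(C)(C)[C@@H]2CC[C@@]1(C)O | intermediate |
| 7 | (E)-8(17)-ene amide | C=C1CC[C@H]2C(C)(C)CCC[C@]2(C)[C@H]1C/C=C(\C)CCC(=O)N(C)C | intermediate |
| 8 | (E)-8(17)-ene acid | C=C1CC[C@H]2C(C)(C)CCC[C@]2(C)[C@H]1C/C=C(\C)CCC(=O)O | intermediate |
| 9 | 2′,4′,6′-trihydroxyacetophenone | CC(=O)c1c(O)cc(O)cc1O | starting material |
| 10 | 2,4,5-trimethoxybenzaldehyde | O=Cc1cc(OC)c(OC)cc1OC | starting material |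
| 11 | chalcone | O=C(/C=C/c1cc(OC)c(OC)cc1OC)c1c(O)cc(O)cc1O | intermediate |
| 12 | 5,7-dihydroxy-2′,4′,5′-trimethoxyflavone | COc1cc(OC)c(-c2cc(=O)c3c(O)cc(O)cc3o2)cc1OC | intermediate |
| 13 | 2-chromonyl-5-methoxy-1,4-benzoquinone | O=C1C=C(OC)C(=O)C=C1c1cc(=O)c2c(O)cc(O)cc2o1 | intermediate |
| 14 | 6-alkyl quinone | C=C1CC[C@H]2C(C)(C)CCC[C@]2(C)[C@H]1C/C=C(\C)CCC1=C(c2cc(=O)c3c(O)cc(O)cc3o2)C(=O)C=C(OC)C1=O | intermediate |
| 15 | 7-deoxo cyclised enedione | C=C1CC[C@H]2C(C)(C)CCC[C@]2(C)[C@H]1C[C@@H]1C(C)=CC[C@H]2C(=O)C(OC)=CC(=O)[C@@]12c1cc(=O)c2c(O)cc(O)cc2o1 | intermediate |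
| 16 | 7-hydroxy-8(17)-ene (C-7 epimers) | C=C1C(O)C[C@H]2C(C)(C)CCC[C@]2(C)[C@H]1C[C@@H]1C(C)=CC[C@H]2C(=O)C(OC)=CC(=O)[C@@]12c1cc(=O)c2c(O)cc(O)cc2o1 | intermediate |
| 17 | dichrostachine L | C=C1C(=O)C[C@H]2C(C)(C)CCC[C@]2(C)[C@H]1C[C@@H]1C(C)=CC[C@H]2C(=O)C(OC)=CC(=O)[C@@]12c1cc(=O)c2c(O)cc(O)cc2o1 | target |

**Total steps:** 12. **Longest linear sequence:** 9 steps, 1 → 2 → 4 → 6 → 7 → 8 → 14 → 15 → 16 → 17.

**Three steps most likely to fail**
1. **Step 10 (quinone–alkene cyclisation).** The risks are 5-exo versus 6-endo closure, methyl transfer from the aluminium reagent, and the wrong C-12 configuration relative to C-1′ and C-9. Fallback: an intermolecular, Lewis-acid-catalysed, exo-selective Diels–Alder of quinone 13 with (E)-labda-8(17),12,14-triene (from sclareol dehydration), followed by the same Steps 11–12.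
2. **Step 9 (radical alkylation).** The risks are C-6′ versus C-3′ regioselectivity and persulfate damage to the free phenols or the 8(17)-alkene. Fallback: build the tether on the arene first. Brominate 2,4,5-trimethoxybenzaldehyde at C-6, Negishi-couple it with the zinc reagent from the alkyl iodide derived from acid 8, then run the chalcone, flavone and CAN steps.
3. **Step 11 (SeO2 chemoselectivity).** The ring trisubstituted alkene, the phenols, and C-17 over-oxidation compete with C-7 hydroxylation. Fallback: install the C-7 oxygen early. Do the allylic oxidation on the 8(17)-ene TBS ether of the sclareolide-derived primary alcohol (before any other alkene exists), carry the protected 7-OH through the route, and leave only the final MnO2 oxidation at the end.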